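The depside is cut at its two aryl–propyl bonds. Ring A (the acyl ring) and ring B (the carboxylic acid ring) each carry n-propyl at C6 and C6′, ortho to the carbonyl-bearing carbons C1 and C1′. Both halves therefore map onto one 6-bromoresorcylic unit made from a single bromoarene. A double Negishi coupling with n-propylzinc bromide forms C6–CH2 and C6′–CH2 in one operation on the finished ester core. It closes no ring and sets no stereocentre. Its precursor is the 6,6′-dibromo depside with the ring A 2-OMe in place and the 4-OH, 2′-OH and CO2H masked as benzyl groups, all removed in one final hydrogenolysis.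

Key step: step 9

Remark on the chemistry: the target has no stereocentre, stereogenic axis or C=C geometry, so it is achiral and no step has to control configuration.
Locants: ring A is unprimed (C1 bears the ester carbonyl). Ring B is primed (C1′ bears CO2H, C4′ the ester oxygen).

Step 1
Reactants: 1 1-bromo-3,5-dimethoxybenzene
Product: 3 2-bromo-4,6-dimethoxybenzaldehyde, via aryl iminium chloride 2 (not isolated)
Conditions: POCl3, DMF, 0 → 90 °C; then ice/H2O
Reagents that add atoms: N,N-dimethylformamide, CN(C)C=O; water, O; phosphoryl chloride, O=P(Cl)(Cl)Cl (chloride of intermediate 2 only)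
Why: Vilsmeier–Haack formylation, in which the chloroiminium electrophile attacks the ring position activated by one para and one ortho methoxy group (next to bromine) and water then hydrolyses iminium 2 to the aldehyde.

Step 2
Reactants: 3 2-bromo-4,6-dimethoxybenzaldehyde
Product: 4 2-bromo-4,6-dihydroxybenzaldehyde
Conditions: BBr3 (4 equiv), CH2Cl2, −78 °C → rt; then ice/H2O
Reagents that add atoms: none
Why: Lewis acid ether cleavage, in which BBr3 binds each methoxy oxygen and bromide removes the methyl group by SN2, while the aryl bromide and the formyl group should stay intact at or below room temperature.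

Step 3
Reactants: 4 2-bromo-4,6-dihydroxybenzaldehyde; 5 benzyl bromide
Product: 6 4-(benzyloxy)-2-bromo-6-hydroxybenzaldehyde
Conditions: BnBr (1.05 equiv), CsHCO3, MeCN, 60 °C
Reagents that add atoms: benzyl bromide (5), BrCc1ccccc1
Why: Regioselective Williamson etherification, because the C6 hydroxyl is hydrogen-bonded to the formyl oxygen and less acidic, so the weak base ionises and benzylates only the C4 hydroxyl.

Step 4
Reactants: 6 4-(benzyloxy)-2-bromo-6-hydroxybenzaldehyde
Product: 7 4-(benzyloxy)-2-bromo-6-methoxybenzaldehyde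
Conditions: MeI, K2CO3, DMF, rt
Reagents that add atoms: iodomethane, CI
Why: Williamson etherification, in which carbonate in a dipolar aprotic solvent ionises the remaining chelated phenol and the non-enolisable aldehyde offers no competing site.

Step 5
Reactants: 7 4-(benzyloxy)-2-bromo-6-methoxybenzaldehyde
Product: 8 4-(benzyloxy)-2-bromo-6-methoxybenzoic acid
Conditions: NaClO2, NaH2PO4, 2-methyl-2-butene (excess), t-BuOH/THF/H2O, 0 °C → rt
Reagents that add atoms: sodium chlorite, [Na+].[O-]Cl=O
Why: Pinnick oxidation, in which chlorous acid adds to the aldehyde and fragments to the acid in a mildly acidic buffer while the alkene removes hypochlorous acid before it can chlorinate the alkoxy-substituted ring.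

Step 6
Reactants: 8 4-(benzyloxy)-2-bromo-6-methoxybenzoic acid; 4 2-bromo-4,6-dihydroxybenzaldehyde
Product: 10 3-bromo-4-formyl-5-hydroxyphenyl 4-(benzyloxy)-2-bromo-6-methoxybenzoate, via mixed trifluoroacetic anhydride 9 (not isolated)
Conditions: (CF3CO)2O, toluene, 0 °C → rt (8 activated first, then 4 added, 1:1)
Reagents that add atoms: trifluoroacetic anhydride, O=C(OC(=O)C(F)(F)F)C(F)(F)F (its atoms stay in intermediate 9 only)
Why: Depside-type esterification through a mixed anhydride, in which 9 ionises readily to an alkoxy-stabilised acylium ion that is taken up by the free C4 hydroxyl of 4 and not by the C6 hydroxyl, which is chelated to and flanked by the formyl group.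

Step 7
Reactants: 10 3-bromo-4-formyl-5-hydroxyphenyl 4-(benzyloxy)-2-bromo-6-methoxybenzoate
Product: 11 4-{[4-(benzyloxy)-2-bromo-6-methoxybenzoyl]oxy}-2-bromo-6-hydroxybenzoic acid
Conditions: NaClO2, NaH2PO4, 2-methyl-2-butene (excess), t-BuOH/THF/H2O, 0 °C → rt
Reagents that add atoms: sodium chlorite, [Na+].[O-]Cl=O
Why: Pinnick oxidation of a salicylaldehyde-type aldehyde, in which the mildly acidic buffer leaves the aryl ester alone and ring B, which carries bromine, acyloxy and formyl groups, is too electron-poor to compete with the scavenger for hypochlorous acid.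

Step 8
Reactants: 11 4-{[4-(benzyloxy)-2-bromo-6-methoxybenzoyl]oxy}-2-bromo-6-hydroxybenzoic acid; 5 benzyl bromide
Product: 13 benzyl 2-(benzyloxy)-4-{[4-(benzyloxy)-2-bromo-6-methoxybenzoyl]oxy}-6-bromobenzoate, via benzyl ester phenol 12 (not isolated)
Conditions: BnBr (2.5 equiv), K2CO3, dry DMF, rt → 40 °C
Reagents that add atoms: benzyl bromide (5), BrCc1ccccc1
Why: Double O-alkylation (carboxylate alkylation followed by Williamson etherification), in which the carboxylate reacts first to give 12 and the chelated phenoxide follows, while the depside carbonyl between bromine and methoxy is shielded from the weak nucleophiles present in the dry medium.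

Step 9
Reactants: 13 benzyl 2-(benzyloxy)-4-{[4-(benzyloxy)-2-bromo-6-methoxybenzoyl]oxy}-6-bromobenzoate; 14 n-propylzinc bromide
Product: 17 benzyl 2-(benzyloxy)-4-{[4-(benzyloxy)-2-methoxy-6-propylbenzoyl]oxy}-6-propylbenzoate, via ring B monopropyl depside 15 (not isolated), via ring A monopropyl depside 16 (not isolated)
Conditions: n-PrZnBr (0.5 M in THF, 3.5 equiv), Pd(OAc)2 (4 mol %), SPhos (8 mol %), THF, 0 °C → rt; then sat. aq NH4Cl
Reagents that add atoms: n-propylzinc bromide (14), CCC[Zn]Br
Why: Pd(0)/SPhos inserts into each C–Br bond, propyl passes from zinc to palladium, and reductive elimination forms C6–CH2 and C6′–CH2, the sequence running once on each ring by way of 15 or 16. The closest known reaction type is the Negishi coupling of primary alkylzinc halides with ortho-substituted, ester-bearing aryl bromides under bulky biarylphosphine–palladium catalysis. No ring is closed and no stereocentre is formed. Both C–Br carbons lie meta to the two ring oxygens, so they receive no resonance donation, and ortho to an ester carbonyl, which speeds insertion. The step needs insertion into C–Br and not into the acyl C–O bond of the aryl ester or the benzylic C–O bonds, and it must avoid cyclisation of the ring A aryl–palladium onto C3′–H or C5′–H; the weak C–Br bond, a phosphine in place of a carbene ligand, room temperature and the absence of base should secure this, and the depside carbonyl flanked by bromine and methoxy is shielded from the organozinc. Fast reductive elimination from the hindered ligand should outrun β-hydride loss, which keeps hydrodebromination and the isopropyl isomer low, and the excess of 14 carries the second coupling to completion.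

Step 10
Reactants: 17 benzyl 2-(benzyloxy)-4-{[4-(benzyloxy)-2-methoxy-6-propylbenzoyl]oxy}-6-propylbenzoate
Product: 18 2-hydroxy-4-[(4-hydroxy-2-methoxy-6-propylbenzoyl)oxy]-6-propylbenzoic acid (target)
Conditions: H2 (1 atm), 10% Pd/C, EtOAc, rt
Reagents that add atoms: none
Why: Catalytic hydrogenolysis, which cleaves all three benzylic C–O bonds under neutral conditions in a non-nucleophilic solvent and leaves the aryl ester, the methyl ether and the decarboxylation-prone salicylic acid unit unchanged.

Compound list
1 | 1-bromo-3,5-dimethoxybenzene | COc1cc(Br)cc(OC)c1 | starting material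
2 | [(2-bromo-4,6-dimethoxyphenyl)methylidene]dimethylammonium chloride | COc1cc(Br)c(C=[N+](C)C)c(OC)c1.[Cl-] | intermediate (not isolated)
3 | 2-bromo-4,6-dimethoxybenzaldehyde | COc1cc(Br)c(C=O)c(OC)c1 | intermediate
4 | 2-bromo-4,6-dihydroxybenzaldehyde | Oc1cc(O)c(C=O)c(Br)c1 | intermediate
5 | benzyl bromide | BrCc1ccccc1 | starting material
6 | 4-(benzyloxy)-2-bromo-6-hydroxybenzaldehyde | O=Cc1c(O)cc(OCc2ccccc2)cc1Br | intermediate
7 | 4-(benzyloxy)-2-bromo-6-methoxybenzaldehyde | COc1cc(OCc2ccccc2)cc(Br)c1C=O | intermediate
8 | 4-(benzyloxy)-2-bromo-6-methoxybenzoic acid | COc1cc(OCc2ccccc2)cc(Br)c1C(=O)O | intermediate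
9 | 4-(benzyloxy)-2-bromo-6-methoxybenzoic trifluoroacetic anhydride | COc1cc(OCc2ccccc2)cc(Br)c1C(=O)OC(=O)C(F)(F)F | intermediate (not isolated)
10 | 3-bromo-4-formyl-5-hydroxyphenyl 4-(benzyloxy)-2-bromo-6-methoxybenzoate | COc1cc(OCc2ccccc2)cc(Br)c1C(=O)Oc1cc(O)c(C=O)c(Br)c1 | intermediate
11 | 4-{[4-(benzyloxy)-2-bromo-6-methoxybenzoyl]oxy}-2-bromo-6-hydroxybenzoic acid | COc1cc(OCc2ccccc2)cc(Br)c1C(=O)Oc1cc(O)c(C(=O)O)c(Br)c1 | intermediate
12 | benzyl 4-{[4-(benzyloxy)-2-bromo-6-methoxybenzoyl]oxy}-2-bromo-6-hydroxybenzoate | COc1cc(OCc2ccccc2)cc(Br)c1C(=O)Oc1cc(O)c(C(=O)OCc2ccccc2)c(Br)c1 | intermediate (not isolated)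
13 | benzyl 2-(benzyloxy)-4-{[4-(benzyloxy)-2-bromo-6-methoxybenzoyl]oxy}-6-bromobenzoate | COc1cc(OCc2ccccc2)cc(Br)c1C(=O)Oc1cc(Br)c(C(=O)OCc2ccccc2)c(OCc2ccccc2)c1 | intermediate (key-step precursor)
14 | n-propylzinc bromide | CCC[Zn]Br | starting material
15 | benzyl 2-(benzyloxy)-4-{[4-(benzyloxy)-2-bromo-6-methoxybenzoyl]oxy}-6-propylbenzoate | COc1cc(OCc2ccccc2)cc(Br)c1C(=O)Oc1cc(CCC)c(C(=O)OCc2ccccc2)c(OCc2ccccc2)c1 | intermediate (not isolated)
16 | benzyl 2-(benzyloxy)-4-{[4-(benzyloxy)-2-methoxy-6-propylbenzoyl]oxy}-6-bromobenzoate | CCCc1cc(OCc2ccccc2)cc(OC)c1C(=O)Oc1cc(Br)c(C(=O)OCc2ccccc2)c(OCc2ccccc2)c1 | intermediate (not isolated)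
17 | benzyl 2-(benzyloxy)-4-{[4-(benzyloxy)-2-methoxy-6-propylbenzoyl]oxy}-6-propylbenzoate | CCCc1cc(OCc2ccccc2)cc(OC)c1C(=O)Oc1cc(CCC)c(C(=O)OCc2ccccc2)c(OCc2ccccc2)c1 | intermediate (key-step product)
18 | 2-hydroxy-4-[(4-hydroxy-2-methoxy-6-propylbenzoyl)oxy]-6-propylbenzoic acid | CCCc1cc(OC(=O)c2c(CCC)cc(O)cc2OC)cc(O)c1C(=O)O | target

Total step count: 10.
Longest linear sequence: 10 steps (1 → 3 → 4 → 6 → 7 → 8 → 10 → 11 → 13 → 17 → 18). Compound 4 enters twice, in steps 3 and 6.

Steps most likely to fail

Step 9. The second coupling may stall. β-Hydride loss from the propyl–palladium species may cause hydrodebromination or chain isomerisation. The fallback sets out from 13 and replaces the sp3 zinc reagent by an allyl donor that cannot undergo this loss. A base-free double Stille allylation (allyltributylstannane, Pd(PPh3)4, toluene, 100 °C) should give benzyl 2-allyl-6-(benzyloxy)-4-{[2-allyl-4-(benzyloxy)-6-methoxybenzoyl]oxy}benzoate F1. After removal of tin residues, hydrogenation under the conditions of step 10 saturates both alkenes, wherever they sit after any isomerisation, and cleaves the three benzyl groups. This comes back to the route at 18.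

Step 6. The two hydroxyls of the formyl phenol may be poorly discriminated. Acyl transfer to this electron-poor phenol may be slow, and the aldehyde may interfere with the anhydride. The fallback sets out from 3 (with 8 as the acid partner) and installs the ring B carboxyl before the coupling.
- Pinnick oxidation of 3 should give 2-bromo-4,6-dimethoxybenzoic acid F2.
- BBr3 in CH2Cl2 should give 2-bromo-4,6-dihydroxybenzoic acid F3.
- BnBr with KHCO3 in DMF at rt alkylates only the carboxylate, giving benzyl 2-bromo-4,6-dihydroxybenzoate F4, the classical type of phenol partner for depside formation.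
- Condensation of F4 with 8 through 9 acylates the unchelated C4′ hydroxyl.

This comes back to the route at 12, which is isolated here and etherified to 13 under the conditions of step 8. Steps 6 and 7 are bypassed.

Step 7. The ring may be chlorinated ortho or para to the free phenol, or the chelated, doubly ortho-substituted aldehyde may oxidise slowly. The fallback sets out from 10 and masks the phenol before the oxidation, which also breaks the hydrogen bond to the formyl group.
- BnBr with K2CO3 in DMF should give 3-(benzyloxy)-5-bromo-4-formylphenyl 4-(benzyloxy)-2-bromo-6-methoxybenzoate F5.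
- Pinnick oxidation should give 2-(benzyloxy)-4-{[4-(benzyloxy)-2-bromo-6-methoxybenzoyl]oxy}-6-bromobenzoic acid F6.
- BnBr with KHCO3 in DMF closes the sequence.

This comes back to the route at 13.

Further compounds
F1 | step 9 | benzyl 2-allyl-6-(benzyloxy)-4-{[2-allyl-4-(benzyloxy)-6-methoxybenzoyl]oxy}benzoate | C=CCc1cc(OCc2ccccc2)cc(OC)c1C(=O)Oc1cc(CC=C)c(C(=O)OCc2ccccc2)c(OCc2ccccc2)c1
F2 | step 6 | 2-bromo-4,6-dimethoxybenzoic acid | COc1cc(Br)c(C(=O)O)c(OC)c1
F3 | step 6 | 2-bromo-4,6-dihydroxybenzoic acid | Oc1cc(O)c(C(=O)O)c(Br)c1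
F4 | step 6 | benzyl 2-bromo-4,6-dihydroxybenzoate | Oc1cc(O)c(C(=O)OCc2ccccc2)c(Br)c1
F5 | step 7 | 3-(benzyloxy)-5-bromo-4-formylphenyl 4-(benzyloxy)-2-bromo-6-methoxybenzoate | COc1cc(OCc2ccccc2)cc(Br)c1C(=O)Oc1cc(Br)c(C=O)c(OCc2ccccc2)c1
F6 | step 7 | 2-(benzyloxy)-4-{[4-(benzyloxy)-2-bromo-6-methoxybenzoyl]oxy}-6-bromobenzoic acid | COc1cc(OCc2ccccc2)cc(Br)c1C(=O)Oc1cc(Br)c(C(=O)O)c(OCc2ccccc2)c1
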